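# Total synthesis proposal for CNP0111873.1: lactone-bridged intramolecular Diels–Alder route

## Analysis of the target

1. The core is a nortricyclene cage (tricyclo[2.2.1.0(2,6)]heptane). C6 is the apex, C1, C7 and C11 are the three one-carbon bridges, and C8–C9–C10 is the cyclopropane, joined to the bridges through C7–C8, C1–C9 and C11–C10. The cage shares its C1–C6 edge with a cyclohexane, ring A (C1–C2–C3–C4–C5–C6).
2. C1 carries the acetoxymethyl carbon C12, C3 the free hydroxyl, C4 and C11 acetoxy groups, C5 two methyl groups and C10 one methyl group.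
3. There are eight stereocentres (C1, C3, C4, C6, C8, C9, C10, C11). The cage ties C6, C8, C9 and C10 together, so only four relationships are free: C12 on C1 faces the C7 bridge (C2 faces C11); the C11 oxygen faces C7 and not C1; O3 and O4 are cis; and both lie on the face of ring A that also holds C12 and C7.
4. The C11 acetate is cyclopropylcarbinyl and ionises readily in acid. The free O3 sits cis to the O4 acetate and invites acyl migration under base. Three esters rule out late nucleophilic or strongly basic steps.
5. The main difficulty is the row of three contiguous fully substituted carbons C5–C6–C1, joined by a fourth quaternary carbon (C10) inside the cyclopropane. In addition, one oxygen out of four must stay free.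
6. The strategy rests on two features. First, C1–C6 and C8–C9 are exactly the two σ-bonds that a cyclopentadiene made of C6, C11, C10, C8 and C7 forms with a C1=C9 alkene; the remaining cage bond C9–C10 is then the 1,3-bond across the resulting norbornene.
7. Second, C12 and O4 lie cis across ring A in a 1,4-relationship, so they can be joined as a lactone. This lactone ties the dienophile to the stereocentres C3 and C4.

## Retrosynthetic reasoning

**31 ⇒ 30 ⇒ 29 (no skeletal bond cut).** O3 stays silylated to the end. 31 arises from 30 by desilylation, and 30 from triol 29 by exhaustive acetylation. O4, O11 and O12 all end as acetates, so they need no mutual differentiation. A silyl ether is preferred to an acetal. Its removal needs neither acid strong enough to ionise the C11 ester nor base that would move the O4 acetyl group.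

**29 ⇒ 28 ⇒ 27 (C9–H to C9–S; C12/O4 retied).** The hydrogen on C9 is traced to a phenylsulfonyl group (28). The C12 alcohol and O4 are traced to the bridging lactone (27). The sulfone is the carbanion handle for the cyclopropane, and the lactone is the stereochemical tie of the key step. Reduction of the lactone comes before desulfonylation, so the electron-transfer step meets only alcohols and a silyl ether.

**27 ⇒ 25 ⇒ 24 (cut C9–C10).** Cutting C9–C10 turns the cage into a norbornane. The forward reaction is attack of the C9 carbanion on the rear side of an exo C10–C11 epoxide (25). This closes the cyclopropane and leaves oxygen on C11 on the C7 side, as the target requires. No other cyclopropane bond can be made this way with the oxygen ending on the correct carbon. Epoxide 25 comes from alkene 24, whose endo face is blocked.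

**24 ⇒ 23 (cut C1–C6 and C8–C9; key disconnection).** These two cuts remove the hardest bond of the molecule, the quaternary–quaternary bond C1–C6 next to CMe2. They also open ring A and the norbornene together. What remains is a monocyclic lactone with only two stereocentres and a cyclopentadiene. The forward cycloaddition has to pick one diene isomer from an equilibrating set, one alkene face and one diene orientation.

**23 ⇒ 22 ⇒ 19 ⇒ 17 (diene masked; cut C1=C9).** The diene is too acidic and too prone to dimerise to be carried, so it is stored as a tertiary allylic silyl ether (22). C9 is added to the lactone enolate as a formyl carbon (19). Its oxygen is then exchanged for sulfur that is already at the sulfone level (sulfinate 20). No oxidant therefore ever meets the electron-rich ring alkene.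

**17 ⇒ 15 ⇒ 14 ⇒ 12 + 13 (cut O4–C12 and C1=C2).** The lactone opens to hydroxy ester 15, the reduction product of enoate 14. Enoate 14 is the cross-metathesis product of terminal alkene 12 and methyl acrylate 13. This brings in C1 and C12 in one step from a bulk chemical.

**12 ⇒ 11 ⇒ 7 + 8 (cut C3–C4).** The anti O3/O4 pair becomes cis once ring A is closed. It is set in one allylboration of aldehyde 7 with a three-carbon unit from allenylboronate 8. Lithiated allyl ethers give Z γ-alkoxyallylboranes and therefore syn products. For this reason a boryl group stands in for O3 on an E reagent and is oxidised afterwards. The steric contrast between the neopentyl O4 and the allylic O3 then lets O3 alone be silylated.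

**7 ⇒ 6 ⇒ 5 ⇒ 4 ⇒ 1 + 2 (cut C5–C6).** The bond between CMe2 and the five-membered ring comes from 1,2-addition of the enolate of 2 to enone 1. The resulting carbinol oxygen later serves as the leaving group that unveils the diene. Silylation (5) suppresses retro-aldol cleavage at the aldehyde stage.

## Alternatives that were turned down

**Alternative 1:**
- *Disconnection.* Both cyclopropane bonds at C9 (C8–C9 and C9–C10) are cut. C9 becomes a carbene equivalent on C1 of a spiro[4.5]decene whose cyclopentene holds C8=C10.
- *Forward key step.* Tosylhydrazone A1 is treated with NaH and heated to give diazoalkane A2. This adds as a 1,3-dipole across C8=C10, and loss of N2 (heat or light) gives A3, which is identical with 30.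
- *In its favour.* Two bonds and three rings form in one operation. No auxiliary group has to be removed afterwards. The product is one deprotection from the target. On late-stage economy it is clearly stronger than the chosen route, which spends six steps after its key step.
- *Against.* A1 already contains everything that is hard: the C5–C6–C1 array, the spiro centre C6 and its relation to C1 and C11. No evident reaction sets these. The dipolarophile is an unactivated trisubstituted alkene and the diazo carbon is neopentyl, so the cycloaddition is slow. Carbene formation with 1,2-alkyl shift from quaternary C1, azine formation and hydrogen shift during N2 loss are realistic exits. NaH with heat also threatens three acetates.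
- *Comparison.* The chosen strategy offers in exchange a key step that itself builds C1–C6 and derives four stereocentres from two easily made ones.

**Alternative 2:**
- *Disconnection.* C5–C6 is cut.
- *Forward key step.* In A4, TiCl4 opens the C4–C5 epoxide at the tertiary carbon C5. The tetrasubstituted silyl enol ether carbon C6 captures the developing cation. Ring A closes by an endo epoxide opening onto a cyclopentenone and gives A5.
- *In its favour.* The reaction runs at low temperature. The epoxide transmits C4 cleanly, and O4 emerges free and distinguished from O3. In mildness and in the differentiation of O4 it is at least equal to the chosen route.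
- *Against.* The new bond joins a tertiary cation to a tetrasubstituted nucleophile flanked by quaternary C1. Hydride shift to the ketone (Meinwald rearrangement), chloride capture and participation of the neighbouring silyl ether should therefore compete. A4 needs the quaternary stereocentre C1 beforehand, on a dimerisation-prone 5,5-disubstituted silyloxycyclopentadiene. The face of C6 is controlled only by the tether. After A5 the cage is still missing: one allyl carbon has to be excised, C8 has to be joined to C9 and C10, and the C11 ketone has to be reduced from its more hindered side to place oxygen toward C7.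
- *Comparison.* The chosen key step delivers the bicyclic cage precursor directly, and the C11 configuration comes from an exo epoxidation.

**Alternative 3:**
- *Disconnection.* C1–C2 and C8–C9 are cut, leading back to a 7-acetoxynorbornadiene.
- *Forward key step.* Bu3SnH converts the Z vinyl iodide A6 into a C2 vinyl radical. This adds to C1 and closes ring A. The C9 radical closes onto C8 (norbornenyl to nortricyclyl), and the C7 radical takes hydrogen, giving A7.
- *In its favour.* It has the highest gain in complexity per step of all four plans. The cyclopropane forms without redox detours and the C11 acetate is in place from the start. On step economy after the key step it beats the chosen route.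
- *Against.* The vinyl radical must attack the fully substituted alkene carbon C1, next to bridgehead C6 and CMe2. Premature reduction, 1,5-hydrogen transfer and attack at C9 are therefore likely. The norbornenyl and nortricyclyl radicals equilibrate, so hydrogen transfer can divide the material between two skeletons. A6 is a tetrasubstituted norbornadiene whose regiochemistry, 7-acetoxy orientation and absolute sense relative to C4 have no obvious source. The enol ether of A7 must still become a C3 alcohol cis to O4, through an α-acetoxy ketone that can epimerise.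
- *Comparison.* The chosen plan offers stereocontrol that can be traced, bond by bond, to C3 and C4.

Key step: step 13

Assumption 1: compounds 4–7, 10–12, 14–19, 21 and 22 are carried as mixtures of epimers at the oxygen-bearing ring carbon (future C6). This centre becomes planar in step 12, and the SMILES leave it undefined.

Assumption 2: 23 is an equilibrating set of cyclopentadiene double-bond isomers and is drawn as the reactive 1-alkyl-3-methyl isomer.

Assumption 3: (−)-diisopinocampheylborane is used as the crystalline reagent derived from (+)-α-pinene.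

## Route

Step 1
Reactants: 1 3-methylcyclopent-2-en-1-one; 2 methyl isobutyrate
Product: 4 methyl 2-(1-hydroxy-3-methylcyclopent-2-en-1-yl)-2-methylpropanoate (racemic), via lithium enolate 3 (not isolated)
Conditions: 2, LiN(iPr)2, THF, −78 °C; 1, −78 °C; AcOH quench at −78 °C
Reagents that add atoms: lithium diisopropylamide, [Li+].CC(C)[N-]C(C)C (lithium, held only in 3)
Why: Aldol-type 1,2-addition of a lithium ester enolate to an enone under kinetic control; the β-methyl group disfavours conjugate addition, and the cold acidic quench prevents retro-aldol cleavage. The new carbinol centre is racemic and is erased in step 12.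

Step 2
Reactants: 4 methyl 2-(1-hydroxy-3-methylcyclopent-2-en-1-yl)-2-methylpropanoate
Product: 5 methyl 2-methyl-2-[3-methyl-1-(triethylsilyloxy)cyclopent-2-en-1-yl]propanoate
Conditions: TESOTf, 2,6-lutidine, CH2Cl2, −78 → −20 °C
Reagents that add atoms: triethylsilyl trifluoromethanesulfonate, CC[Si](CC)(CC)OS(=O)(=O)C(F)(F)F
Why: Silyl triflate silylation of a hindered tertiary alcohol under buffered conditions. The ether blocks retro-aldol cleavage at the aldehyde stage and protects the acid-labile tertiary allylic alcohol until it is needed as a leaving group.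

Step 3
Reactants: 5 methyl 2-methyl-2-[3-methyl-1-(triethylsilyloxy)cyclopent-2-en-1-yl]propanoate
Product: 6 2-methyl-2-[3-methyl-1-(triethylsilyloxy)cyclopent-2-en-1-yl]propan-1-ol
Conditions: LiAlH4, Et2O, 0 °C
Reagents that add atoms: none
Why: Hydride reduction of a neopentyl ester; the isolated alkene and the silyl ether are inert to LiAlH4.

Step 4
Reactants: 6 2-methyl-2-[3-methyl-1-(triethylsilyloxy)cyclopent-2-en-1-yl]propan-1-ol
Product: 7 2-methyl-2-[3-methyl-1-(triethylsilyloxy)cyclopent-2-en-1-yl]propanal
Conditions: Pr4N[RuO4] (cat.), N-methylmorpholine N-oxide, 4 Å MS, CH2Cl2, rt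
Reagents that add atoms: none
Why: Ley–Griffith oxidation under neutral conditions. The aldehyde has no α-hydrogen, so it can neither enolise nor eliminate.

Step 5
Reactants: 7 2-methyl-2-[3-methyl-1-(triethylsilyloxy)cyclopent-2-en-1-yl]propanal; 8 allenylboronic acid pinacol ester
Product: 11 (3S,4R)-5-methyl-5-[3-methyl-1-(triethylsilyloxy)cyclopent-2-en-1-yl]hex-1-ene-3,4-diol, via E borylallylborane 9 (not isolated), via borinate boronate adduct 10 (not isolated)
Conditions: 8, (−)-Ipc2BH [from (+)-α-pinene], THF, 0 °C; 7, −78 °C; NaOH, H2O2, 0 °C → rt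
Reagents that add atoms: hydrogen peroxide, OO (oxygen on C3); (−)-diisopinocampheylborane, B([C@@H]1C[C@@H]2C[C@H]([C@H]1C)C2(C)C)[C@@H]1C[C@@H]2C[C@H]([C@H]1C)C2(C)C (boron and terpene groups, held only in 9 and 10)
Why: Hydroboration of the allene puts the dialkylboryl group on the terminal carbon, and reversible 1,3-boratropic shifts leave the more stable E γ-borylallylborane 9. Its chair-like allylboration transition state converts E geometry into the anti relationship, while the isopinocampheyl groups from (+)-α-pinene select the aldehyde face that gives 4R. Oxidation of the C3–B bond with retention then gives 3S.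

Step 6
Reactants: 11 (3S,4R)-5-methyl-5-[3-methyl-1-(triethylsilyloxy)cyclopent-2-en-1-yl]hex-1-ene-3,4-diol
Product: 12 (3S,4R)-3-(tert-butyldimethylsilyloxy)-5-methyl-5-[3-methyl-1-(triethylsilyloxy)cyclopent-2-en-1-yl]hex-1-en-4-ol
Conditions: TBSCl (1.1 equiv), imidazole, DMF, 0 °C → rt
Reagents that add atoms: tert-butyldimethylsilyl chloride, CC(C)(C)[Si](C)(C)Cl
Why: Steric differentiation of a diol. O4 is neopentyl, next to the quaternary C5 with its bulky ring, so the allylic O3 is silylated first; migration to the more hindered O4 is unfavourable.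

Step 7
Reactants: 12 (3S,4R)-3-(tert-butyldimethylsilyloxy)-5-methyl-5-[3-methyl-1-(triethylsilyloxy)cyclopent-2-en-1-yl]hex-1-en-4-ol; 13 methyl acrylate
Product: 14 methyl (2E,4S,5R)-4-(tert-butyldimethylsilyloxy)-5-hydroxy-6-methyl-6-[3-methyl-1-(triethylsilyloxy)cyclopent-2-en-1-yl]hept-2-enoate
Conditions: 13 (excess), second-generation Hoveyda–Grubbs catalyst RuCl2(H2IMes)(=CH-C6H4-2-OiPr) (cat.), CH2Cl2, 40 °C
Reagents that add atoms: none
Why: Olefin cross-metathesis of a monosubstituted allylic ether with an electron-poor acrylate, which gives the E enoate. The trisubstituted ring alkene is flanked by a fully substituted carbon and does not engage the ruthenium carbene.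

Step 8
Reactants: 14 methyl (2E,4S,5R)-4-(tert-butyldimethylsilyloxy)-5-hydroxy-6-methyl-6-[3-methyl-1-(triethylsilyloxy)cyclopent-2-en-1-yl]hept-2-enoate
Product: 15 methyl (4S,5R)-4-(tert-butyldimethylsilyloxy)-5-hydroxy-6-methyl-6-[3-methyl-1-(triethylsilyloxy)cyclopent-2-en-1-yl]heptanoate
Conditions: Cu(OAc)2·H2O (cat.), 1,2-(Ph2P)2C6H4 (cat.), (EtO)2MeSiH, t-BuOH, PhMe, rt
Reagents that add atoms: none
Why: Conjugate reduction by a phosphine-ligated hydride of monovalent copper, which touches only the enoate. Electron-transfer reductants are avoided because they would expel the γ-silyloxy group, and heterogeneous hydrogenation is avoided because of the allylic C–O bond and the ring alkene.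

Step 9
Reactants: 15 methyl (4S,5R)-4-(tert-butyldimethylsilyloxy)-5-hydroxy-6-methyl-6-[3-methyl-1-(triethylsilyloxy)cyclopent-2-en-1-yl]heptanoate
Product: 17 (5S,6R)-5-(tert-butyldimethylsilyloxy)-6-{2-[3-methyl-1-(triethylsilyloxy)cyclopent-2-en-1-yl]propan-2-yl}oxan-2-one, via hydroxy acid 16 (not isolated)
Conditions: LiOH, THF–MeOH–H2O, rt; dilute HCl to pH 5, 0 °C, extraction; DCC, DMAP (cat.), CH2Cl2, 0 °C → rt
Reagents that add atoms: lithium hydroxide, [Li+].[OH-] (oxygen, held only in 16)
Why: Saponification followed by Steglich-type carbodiimide lactonisation. The basic and near-neutral media spare the tertiary allylic silyl ether, which acid-catalysed lactonisation would ionise. With O3 silylated, only the six-membered lactone through O4 can form.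

Step 10
Reactants: 17 (5S,6R)-5-(tert-butyldimethylsilyloxy)-6-{2-[3-methyl-1-(triethylsilyloxy)cyclopent-2-en-1-yl]propan-2-yl}oxan-2-one
Product: 19 (3Z,5S,6R)-3-(hydroxymethylidene) derivative of lactone 17 (chelated enol of the α-formyl lactone), via lactone lithium enolate 18 (not isolated)
Conditions: LiN(iPr)2, THF, −78 °C; HCO2Et, −78 → −20 °C; AcOH quench
Reagents that add atoms: ethyl formate, CCOC=O (C9 and its oxygen); lithium diisopropylamide, [Li+].CC(C)[N-]C(C)C (lithium, held only in 18)
Why: Crossed Claisen condensation (formylation) of a lactone enolate; the product rests as its stabilised enolate, which stops further reaction. The silyloxy group is γ to the carbonyl, so it cannot be lost from the enolate by β-elimination.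

Step 11
Reactants: 19 (3Z,5S,6R)-3-(hydroxymethylidene) lactone; 20 sodium benzenesulfinate
Product: 22 (3E,5S,6R)-5-(tert-butyldimethylsilyloxy)-6-{2-[3-methyl-1-(triethylsilyloxy)cyclopent-2-en-1-yl]propan-2-yl}-3-[(phenylsulfonyl)methylidene]oxan-2-one, via enol mesylate 21 (not isolated)
Conditions: MsCl, Et3N, CH2Cl2, −30 °C; 20, DMF, 0 °C → rt
Reagents that add atoms: methanesulfonyl chloride, CS(=O)(=O)Cl (held only in 21)
Why: O-sulfonylation of the enol, then addition–elimination (vinylic substitution) by the soft sulfur nucleophile, as is known for β-halo- and β-sulfonyloxyacrylates. Reversible sulfinate addition should equilibrate the alkene to the E isomer, with sulfonyl trans to the carbonyl. Because sulfur enters at the sulfone level, no peracid oxidation is needed next to the electron-rich ring alkene.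

Step 12
Reactants: 22 (3E,5S,6R)-sulfonylmethylidene lactone with tertiary allylic silyl ether
Product: 23 (3E,5S,6R)-5-(tert-butyldimethylsilyloxy)-6-[2-(3-methylcyclopenta-1,3-dien-1-yl)propan-2-yl]-3-[(phenylsulfonyl)methylidene]oxan-2-one (with its 1,5-hydrogen-shift isomers)
Conditions: camphorsulfonic acid (cat.), CH2Cl2, 0 °C → rt; NaHCO3 wash; used at once
Reagents that add atoms: none
Why: Acid-catalysed E1 loss of silanol through the 1,3-dialkylcyclopentenyl cation, the standard passage from cyclopentenone 1,2-adducts to substituted cyclopentadienes. The secondary silyl ether and the lactone cannot ionise under catalytic anhydrous acid, and the absence of base keeps the vinyl sulfone in place.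

Step 13
Reactants: 23 (3E,5S,6R)-cyclopentadienyl sulfonylmethylidene lactone
Product: 24 lactone-bridged norbornene sulfone (bicyclo[2.2.1]heptene with bridgeheads C6 and C8, bridge C7, alkene C10=C11 with methyl on C10; ring A closed and still spanned by O4–C12(=O); C12 exo, C2 and PhSO2 endo; 3-OTBS)
Conditions: PhMe (0.005 M), BHT, base-washed sealed tube, 160–180 °C
Reagents that add atoms: none
Why: The reaction is a concerted, asynchronous, suprafacial [4+2] cycloaddition (type 1 intramolecular Diels–Alder) fed by fast 1,5-hydrogen shifts among the diene isomers; the closest known reaction type is the thermal intramolecular Diels–Alder reaction of 1-alkylcyclopentadienes generated by such shifts, and α-alkylidene lactones are established dienophiles. Ring A closes in the fused mode over the four-atom tether C2–C5, with C1 bonding to the tethered diene terminus C6; since O4–C12 already spans C4 and C1, the lactone must adopt a boat with the C4–C5 bond as flagpole, and ring A emerges as part of a 2-oxabicyclo[2.2.2]octan-3-one. The second ring is the cyclohexene C6–C11=C10–C8–C9–C1 of the cycloaddition, which C7 bridges to give the bicyclo[2.2.1]heptene. C1 is controlled by C4, because only the alkene face syn to the C4–C5 bond lies within reach of C6, so C3 and C4 fix the absolute sense. C6 and C8 are set together by the orientation of the diene; the required one places C12 exo (under C7) and C2 endo (under C10=C11), which is the orientation α-alkylidene lactones favour because the ring CH2 avoids the diene CH2, and in the E alkene it also puts the sulfonyl group endo, its own mild preference. C9 follows from the E geometry by suprafacial addition and has no later consequence. Isomer selection is needed: isomers with the chain on an inner or sp3 ring carbon cannot reach C1=C9 without a bridgehead alkene, and the 1,4-disubstituted isomer would have to bond C9 to the methyl-bearing C10, so the pool should drain through 23, in which both substituents raise the orbital coefficient at the free terminus C8, matched with C9, the β-carbon of the enoate. High dilution and BHT suppress dimerisation, and the neutral medium keeps the vinyl sulfone from slipping to the allyl sulfone.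

Step 14
Reactants: 24 lactone-bridged norbornene sulfone
Product: 25 exo-C10,C11-epoxide of 24
Conditions: mCPBA, NaHCO3, CH2Cl2, 0 °C → rt
Reagents that add atoms: 3-chloroperoxybenzoic acid, OOC(=O)c1cccc(Cl)c1
Why: Prilezhaev epoxidation of the only nucleophilic π-bond. The endo face is covered by C2 and the sulfonyl group, so oxygen arrives from the exo (C7) side. This sets C11 for good and C10 provisionally.

Step 15
Reactants: 25 exo-C10,C11-epoxide
Product: 27 nortricyclanol sulfone lactone (C9–C10 closed, PhSO2 on C9, C11–OH facing C7, lactone and 3-OTBS retained), via lithiated sulfone 26 (not isolated)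
Conditions: LiN(iPr)2, THF, −78 → 0 °C; AcOH quench
Reagents that add atoms: lithium diisopropylamide, [Li+].CC(C)[N-]C(C)C (lithium, held only in 26)
Why: Deprotonation α to the sulfone gives a configurationally labile carbanion whose endo lobe lies directly behind the exo C10–O bond, so a 3-exo-tet opening with inversion at C10 closes the cyclopropane; this is the known epoxy-sulfone type cyclisation of exo-epoxynorbornanes bearing an acidifying group on the 1,3-related carbon. C11 keeps its oxygen on the C7 side. The lactone has no α-hydrogen and is not attacked by the hindered amide.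

Step 16
Reactants: 27 nortricyclanol sulfone lactone
Product: 28 sulfonyl triol (C12–OH, C4–OH, C11–OH; PhSO2 on C9; 3-OTBS)
Conditions: LiAlH4, THF, 0 °C → rt
Reagents that add atoms: none
Why: Hydride reduction of the strained bridged lactone to the primary alcohol and the C4 alcohol. The fully substituted aryl sulfone and the silyl ether are inert, and migration of silicon to the more hindered O4 is unfavourable.

Step 17
Reactants: 28 sulfonyl triol
Product: 29 triol (C12–OH, C4–OH, C11–OH; C9–H; 3-OTBS)
Conditions: Na(Hg) (6 % Na), Na2HPO4, MeOH–THF, −10 °C → rt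
Reagents that add atoms: none
Why: Reductive desulfonylation by electron transfer, known for cyclopropyl phenyl sulfones. The cage allows only one position for the new C9–H, and no leaving group sits β to C9, so the cyclopropyl intermediate can only be protonated.

Step 18
Reactants: 29 triol
Product: 30 triacetate 3-O-tert-butyldimethylsilyl ether
Conditions: Ac2O, DMAP, pyridine, rt → 50 °C
Reagents that add atoms: acetic anhydride, CC(=O)OC(C)=O
Why: DMAP-catalysed exhaustive acylation. The neopentyl-type secondary alcohols at C4 and C11 need the acylpyridinium catalyst and mild heating, and the non-acidic medium is safe for the cyclopropylcarbinyl position.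

Step 19
Reactants: 30 triacetate 3-O-tert-butyldimethylsilyl ether
Product: 31 CNP0111873.1 (target)
Conditions: HF·pyridine, pyridine, THF, 0 °C → rt
Reagents that add atoms: none
Why: Fluoride-induced desilylation in a buffered, weakly acidic medium. No alkoxide is formed, so the O4 acetyl group should not migrate to O3, and the acidity is too low to ionise the C11 acetate.

## Compound list

1 | 3-methylcyclopent-2-en-1-one | CC1=CC(=O)CC1 | starting material
2 | methyl isobutyrate | COC(=O)C(C)C | starting material
3 | lithium enolate of 2 | [Li+].[O-]C(OC)=C(C)C | intermediate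
4 | methyl 2-(1-hydroxy-3-methylcyclopent-2-en-1-yl)-2-methylpropanoate (racemic) | COC(=O)C(C)(C)C1(O)C=C(C)CC1 | intermediate
5 | methyl 2-methyl-2-[3-methyl-1-(triethylsilyloxy)cyclopent-2-en-1-yl]propanoate | COC(=O)C(C)(C)C1(O[Si](CC)(CC)CC)C=C(C)CC1 | intermediate
6 | 2-methyl-2-[3-methyl-1-(triethylsilyloxy)cyclopent-2-en-1-yl]propan-1-ol | OCC(C)(C)C1(O[Si](CC)(CC)CC)C=C(C)CC1 | intermediate
7 | 2-methyl-2-[3-methyl-1-(triethylsilyloxy)cyclopent-2-en-1-yl]propanal | O=CC(C)(C)C1(O[Si](CC)(CC)CC)C=C(C)CC1 | intermediate
8 | allenylboronic acid pinacol ester | C=C=CB1OC(C)(C)C(C)(C)O1 | starting material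
9 | (E)-3-(pinacolatoboryl)allyl-bis(isopinocampheyl)borane, terpene groups from (+)-α-pinene | CC1(C)OB(/C=C/CB([C@@H]2C[C@@H]3C[C@H]([C@H]2C)C3(C)C)[C@@H]2C[C@@H]3C[C@H]([C@H]2C)C3(C)C)OC1(C)C | intermediate
10 | anti adduct: O4 bis(isopinocampheyl)borinate, C3 pinacol boronate | C=C[C@H](B1OC(C)(C)C(C)(C)O1)[C@H](OB([C@@H]2C[C@@H]3C[C@H]([C@H]2C)C3(C)C)[C@@H]2C[C@@H]3C[C@H]([C@H]2C)C3(C)C)C(C)(C)C1(O[Si](CC)(CC)CC)C=C(C)CC1 | intermediate
11 | (3S,4R)-5-methyl-5-[3-methyl-1-(triethylsilyloxy)cyclopent-2-en-1-yl]hex-1-ene-3,4-diol | C=C[C@H](O)[C@H](O)C(C)(C)C1(O[Si](CC)(CC)CC)C=C(C)CC1 | intermediate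
12 | (3S,4R)-3-(tert-butyldimethylsilyloxy)-5-methyl-5-[3-methyl-1-(triethylsilyloxy)cyclopent-2-en-1-yl]hex-1-en-4-ol | C=C[C@H](O[Si](C)(C)C(C)(C)C)[C@H](O)C(C)(C)C1(O[Si](CC)(CC)CC)C=C(C)CC1 | intermediate
13 | methyl acrylate | C=CC(=O)OC | starting material
14 | methyl (2E,4S,5R)-4-(tert-butyldimethylsilyloxy)-5-hydroxy-6-methyl-6-[3-methyl-1-(triethylsilyloxy)cyclopent-2-en-1-yl]hept-2-enoate | COC(=O)/C=C/[C@H](O[Si](C)(C)C(C)(C)C)[C@H](O)C(C)(C)C1(O[Si](CC)(CC)CC)C=C(C)CC1 | intermediate
15 | methyl (4S,5R)-4-(tert-butyldimethylsilyloxy)-5-hydroxy-6-methyl-6-[3-methyl-1-(triethylsilyloxy)cyclopent-2-en-1-yl]heptanoate | COC(=O)CC[C@H](O[Si](C)(C)C(C)(C)C)[C@H](O)C(C)(C)C1(O[Si](CC)(CC)CC)C=C(C)CC1 | intermediate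
16 | hydroxy acid corresponding to 15 | OC(=O)CC[C@H](O[Si](C)(C)C(C)(C)C)[C@H](O)C(C)(C)C1(O[Si](CC)(CC)CC)C=C(C)CC1 | intermediate
17 | (5S,6R)-5-(tert-butyldimethylsilyloxy)-6-{2-[3-methyl-1-(triethylsilyloxy)cyclopent-2-en-1-yl]propan-2-yl}oxan-2-one | O=C1O[C@H](C(C)(C)C2(O[Si](CC)(CC)CC)C=C(C)CC2)[C@@H](O[Si](C)(C)C(C)(C)C)CC1 | intermediate
18 | lithium enolate of 17 | [Li+].[O-]C1=CC[C@H](O[Si](C)(C)C(C)(C)C)[C@H](O1)C(C)(C)C1(O[Si](CC)(CC)CC)C=C(C)CC1 | intermediate
19 | (3Z,5S,6R)-3-(hydroxymethylidene) derivative of 17 | O=C1O[C@H](C(C)(C)C2(O[Si](CC)(CC)CC)C=C(C)CC2)[C@@H](O[Si](C)(C)C(C)(C)C)C/C1=C/O | intermediate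
20 | sodium benzenesulfinate | [Na+].[O-]S(=O)c1ccccc1 | starting material
21 | enol mesylate of 19 (alkene geometry not defined) | O=C1O[C@H](C(C)(C)C2(O[Si](CC)(CC)CC)C=C(C)CC2)[C@@H](O[Si](C)(C)C(C)(C)C)CC1=COS(C)(=O)=O | intermediate
22 | (3E,5S,6R)-3-[(phenylsulfonyl)methylidene] lactone with tertiary allylic triethylsilyl ether | O=C1O[C@H](C(C)(C)C2(O[Si](CC)(CC)CC)C=C(C)CC2)[C@@H](O[Si](C)(C)C(C)(C)C)C/C1=C\S(=O)(=O)c1ccccc1 | intermediate
23 | (3E,5S,6R)-5-(tert-butyldimethylsilyloxy)-6-[2-(3-methylcyclopenta-1,3-dien-1-yl)propan-2-yl]-3-[(phenylsulfonyl)methylidene]oxan-2-one | O=C1O[C@H](C(C)(C)C2=CC(C)=CC2)[C@@H](O[Si](C)(C)C(C)(C)C)C/C1=C\S(=O)(=O)c1ccccc1 | intermediate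
24 | lactone-bridged norbornene sulfone (C12 exo; C2 and PhSO2 endo) | O=C1O[C@H]2[C@@H](O[Si](C)(C)C(C)(C)C)C[C@@]13[C@H](S(=O)(=O)c4ccccc4)[C@H]4C[C@@]3(C=C4C)C2(C)C | intermediate
25 | exo-C10,C11-epoxide of 24 | O=C1O[C@H]2[C@@H](O[Si](C)(C)C(C)(C)C)C[C@@]13[C@H](S(=O)(=O)c4ccccc4)[C@H]4C[C@@]3([C@@H]5O[C@@]54C)C2(C)C | intermediate
26 | C9-lithiated sulfone of 25 | [Li+].O=C1O[C@H]2[C@@H](O[Si](C)(C)C(C)(C)C)C[C@@]13[C-](S(=O)(=O)c4ccccc4)[C@H]4C[C@@]3([C@@H]5O[C@@]54C)C2(C)C | intermediate
27 | nortricyclanol sulfone lactone (C11–OH facing C7) | O=C1O[C@H]2[C@@H](O[Si](C)(C)C(C)(C)C)C[C@@]13[C@@]4(S(=O)(=O)c5ccccc5)[C@H]5C[C@@]3([C@H](O)[C@@]45C)C2(C)C | intermediate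
28 | sulfonyl triol | OC[C@]12C[C@H](O[Si](C)(C)C(C)(C)C)[C@H](O)C(C)(C)[C@]13C[C@@H]1[C@@]2(S(=O)(=O)c4ccccc4)[C@]1(C)[C@H]3O | intermediate
29 | triol 3-O-tert-butyldimethylsilyl ether | OC[C@]12C[C@H](O[Si](C)(C)C(C)(C)C)[C@H](O)C(C)(C)[C@]13C[C@@H]1[C@H]2[C@]1(C)[C@H]3O | intermediate
30 | triacetate 3-O-tert-butyldimethylsilyl ether | CC(=O)OC[C@]12C[C@H](O[Si](C)(C)C(C)(C)C)[C@H](OC(C)=O)C(C)(C)[C@]13C[C@@H]1[C@H]2[C@]1(C)[C@H]3OC(C)=O | intermediate
31 | CNP0111873.1 | CC(=O)OC[C@]12C[C@H](O)[C@H](OC(C)=O)C(C)(C)[C@]13C[C@@H]1[C@H]2[C@]1(C)[C@H]3OC(C)=O | target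

## Step count and least certain steps

Total step count: 19. Longest linear sequence: 19 steps (from 1 and 2 to 31). Compounds 8, 13 and 20 enter as purchased compounds.

**Step 13 (key step).**
- *Risk.* The cycloaddition may be too slow or may revert. The lactone must reach a boat with a tert-alkyl group as flagpole while a bond forms between two fully substituted carbons next to CMe2. Several processes could then take over: dimerisation of the diene, drift of the double bond out of conjugation with the sulfone, cycloaddition through the 1,4-disubstituted diene isomer (bonding C9 to C10), or weak discrimination between the two diene orientations.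

**Step 15.**
- *Risk.* Displacement at the fully substituted C10 may be slower than base-induced isomerisation of the epoxide through the C10 methyl group, or slower than cationic skeletal rearrangement triggered by lithium coordination.
- *Fallback.* The leaving group is changed. The fallback sets out from 24 and returns at 27.
  - OsO4 (cat.) with N-methylmorpholine N-oxide adds from the exo face to give the exo,cis-diol F1.
  - SOCl2 and Et3N give the cyclic sulfite F2, and RuCl3 (cat.) with NaIO4 gives the cyclic sulfate F3.
  - LiN(iPr)2 then closes the cyclopropane by expelling the much better tertiary sulfate, giving the C11 sulfate monoester salt F4.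
  - The S–O bond of F4 is solvolysed in wet dioxane with a trace of acid to give 27.

**Step 12.**
- *Risk.* The allyl cation may be captured before it loses a proton, by the O3 silyl ether oxygen (five-membered ring) or by the lactone carbonyl. The secondary silyl ether may be lost, or the freshly formed diene may oligomerise under acid.
- *Fallback.* The mechanism is changed from ionisation to a syn-elimination. The fallback sets out from 22 and returns at 23. Buffered HF·pyridine removes the triethylsilyl group to give the tertiary allylic alcohol F5. Burgess reagent in benzene at 50 °C then dehydrates F5 under neutral conditions to 23.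

**Step 5.**
- *Risk.* The α-quaternary aldehyde may add too slowly at −78 °C. Warming would erode facial selectivity and let the first-formed allylboronate react with a second aldehyde molecule. The racemic ring centre may make one epimer react with lower selectivity.
- *Fallback.* The stoichiometric chiral borane is replaced by Brønsted acid catalysis with a true γ-silyloxy reagent. The fallback sets out from 7 and returns at 12, so step 6 is no longer needed.
  - tert-Butyldimethyl(prop-2-ynyloxy)silane and pinacolborane with ZrCp2(H)Cl (cat.) give the alkenylboronate F6.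
  - [Ir(cod)(PPh2Me)2]PF6 (cat., activated with H2) moves the double bond to give the E γ-silyloxyallylboronate F7.
  - F7 adds to 7 under catalysis by the enantiomer of 3,3'-bis(2,4,6-triisopropylphenyl)-BINOL hydrogen phosphate that attacks the same aldehyde face. This gives the borate ester F8, which is hydrolysed on work-up to 12.

**Step 11.**
- *Risk.* Sulfinate may be too weak a nucleophile for the hindered enol mesylate. Hydrolysis back to 19, deformylation, or amine-induced migration of the new double bond with loss of the O3 silyloxy group could then compete.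
- *Fallback.* Sulfur is brought in at the sulfide level. The fallback sets out from 19 (through 21) and returns at 22. Thiophenol and Et3N convert 21 into the phenylthiomethylene lactone F9. (NH4)6Mo7O24 (cat.) with H2O2 in ethanol, which spares unactivated alkenes, oxidises F9 through the sulfoxide F10 to 22.

## Further compounds

F1 | step 15 | exo,cis-C10,C11-diol of 24 | O=C1O[C@H]2[C@@H](O[Si](C)(C)C(C)(C)C)C[C@@]13[C@H](S(=O)(=O)c4ccccc4)[C@H]4C[C@@]3([C@H](O)[C@@]4(O)C)C2(C)C
F2 | step 15 | cyclic sulfite of F1 (sulfur configuration not defined) | O=C1O[C@H]2[C@@H](O[Si](C)(C)C(C)(C)C)C[C@@]13[C@H](S(=O)(=O)c4ccccc4)[C@H]4C[C@@]3([C@@H]5OS(=O)O[C@@]54C)C2(C)C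
F3 | step 15 | cyclic sulfate of F1 | O=C1O[C@H]2[C@@H](O[Si](C)(C)C(C)(C)C)C[C@@]13[C@H](S(=O)(=O)c4ccccc4)[C@H]4C[C@@]3([C@@H]5OS(=O)(=O)O[C@@]54C)C2(C)C
F4 | step 15 | lithium salt of the C11 sulfate monoester of 27 | [Li+].O=C1O[C@H]2[C@@H](O[Si](C)(C)C(C)(C)C)C[C@@]13[C@@]4(S(=O)(=O)c5ccccc5)[C@H]5C[C@@]3([C@H](OS(=O)(=O)[O-])[C@@]45C)C2(C)C
F5 | step 12 | tertiary allylic alcohol from 22 | O=C1O[C@H](C(C)(C)C2(O)C=C(C)CC2)[C@@H](O[Si](C)(C)C(C)(C)C)C/C1=C\S(=O)(=O)c1ccccc1
F6 | step 5 | (E)-3-(tert-butyldimethylsilyloxy)prop-1-enylboronic acid pinacol ester | CC(C)(C)[Si](C)(C)OC/C=C/B1OC(C)(C)C(C)(C)O1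
F7 | step 5 | (E)-3-(tert-butyldimethylsilyloxy)allylboronic acid pinacol ester | CC(C)(C)[Si](C)(C)O/C=C/CB1OC(C)(C)C(C)(C)O1
F8 | step 5 | O4 pinacol borate ester of 12 | C=C[C@H](O[Si](C)(C)C(C)(C)C)[C@H](OB1OC(C)(C)C(C)(C)O1)C(C)(C)C1(O[Si](CC)(CC)CC)C=C(C)CC1
F9 | step 11 | 3-[(phenylthio)methylidene] lactone (sulfur cis to C2) | O=C1O[C@H](C(C)(C)C2(O[Si](CC)(CC)CC)C=C(C)CC2)[C@@H](O[Si](C)(C)C(C)(C)C)C/C1=C\Sc1ccccc1
F10 | step 11 | 3-[(phenylsulfinyl)methylidene] lactone (sulfur configuration not defined) | O=C1O[C@H](C(C)(C)C2(O[Si](CC)(CC)CC)C=C(C)CC2)[C@@H](O[Si](C)(C)C(C)(C)C)C/C1=C\S(=O)c1ccccc1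
A1 | alternative 1 | C9 N-tosylhydrazone on the spiro[4.5]decene triacetate 3-O-silyl ether | CC(=O)OC[C@]1(/C=N/NS(=O)(=O)c2ccc(C)cc2)C[C@H](O[Si](C)(C)C(C)(C)C)[C@H](OC(C)=O)C(C)(C)[C@]13CC=C(C)[C@H]3OC(C)=O
A2 | alternative 1 | C9 diazoalkane derived from A1 | CC(=O)OC[C@]1(C=[N+]=[N-])C[C@H](O[Si](C)(C)C(C)(C)C)[C@H](OC(C)=O)C(C)(C)[C@]13CC=C(C)[C@H]3OC(C)=O
A3 | alternative 1 | C3 silyl ether of the target (same structure as 30) | CC(=O)OC[C@]12C[C@H](O[Si](C)(C)C(C)(C)C)[C@H](OC(C)=O)C(C)(C)[C@]13C[C@@H]1[C@H]2[C@]1(C)[C@H]3OC(C)=O
A4 | alternative 2 | C4,C5-epoxide tethered to a 5,5-disubstituted 2-(trimethylsilyloxy)cyclopentadiene with allyl on C6 | c1ccccc1COC[C@@]1(C[C@H](O[Si](C)(C)C(C)(C)C)[C@@H]2OC2(C)C)C=C(C)C(O[Si](C)(C)C)=C1CC=C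
A5 | alternative 2 | ring A-fused cyclopentenone with C6 allyl and free C4 hydroxyl | c1ccccc1COC[C@]12C[C@H](O[Si](C)(C)C(C)(C)C)[C@H](O)C(C)(C)[C@@]1(CC=C)C(=O)C(C)=C2
A6 | alternative 3 | 7-acetoxynorbornadiene carrying the (Z)-vinyl iodide side chain on C6 | CC(=O)OCC1=C[C@@]2(C)C=C[C@]1(C(C)(C)[C@@H](OC(C)=O)/C(O[Si](C)(C)C(C)(C)C)=C/I)[C@@H]2OC(C)=O
A7 | alternative 3 | cage triacetate with ring A silyl enol ether | CC(=O)OC[C@]12C=C(O[Si](C)(C)C(C)(C)C)[C@H](OC(C)=O)C(C)(C)[C@]13C[C@@H]1[C@H]2[C@]1(C)[C@H]3OC(C)=O
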